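The chroman-2-one is cut through ring A. Its C4 stereocentre, flanked by C3–C2 (lactone) and C4a–C8a (ring A), is the midpoint of a 3-phenylpentanedioic acid, so enantioselective opening of the prochiral anhydride fixes C4 before ring A exists. Ring A is then built on the free acid arm by a thermal vinylketene/ynol ether benzannulation: a 4-alkyl-3-silyloxycyclobutenone carrying the ester chain and a silyl ynol ether carrying the dioxolane-masked acyl chain form C8–C8a, C6–C7 and C4a–C8a in one operation. The product has O5 and O7 silylated and only the C8a hydroxyl free, which settles both the lactone oxygen and the acyl position.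

Key step: step 9

Assumption: the quinidine-derived catalyst of step 1 is taken to give the (S)-hemiester; if the sense of induction is the opposite, its quinine-derived pseudoenantiomer is used and nothing else changes.

Remark on design: the C8 acyl chain is carried as a dioxolane and not as a silylated benzylic carbinol, because an oxygen leaving group on a carbon attached to the trioxygenated ring would ionise under the acid needed for lactonisation. The ketal returns the ketone in that same acid step and adds no stereocentre.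

Step 1
Reactants: 1 3-phenylglutaric anhydride
Product: 2 (3S)-5-methoxy-5-oxo-3-phenylpentanoic acid
Conditions: MeOH (10 equiv), N-[(9R)-6′-methoxycinchonan-9-yl]-3,5-bis(trifluoromethyl)benzenesulfonamide (10 mol%), MTBE, rt
Reagents that add atoms: methanol CO
Why: Cinchona-sulfonamide-catalysed desymmetrising methanolysis of a prochiral cyclic anhydride, in which the quinuclidine nitrogen activates methanol as a general base while the sulfonamide N–H binds one of the two enantiotopic carbonyl groups, so that the catalyst's choice of carbonyl sets the C3 stereocentre (the later C4).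

Step 2
Reactants: 2 (3S)-5-methoxy-5-oxo-3-phenylpentanoic acid
Product: 3 methyl (3R)-5-chloro-5-oxo-3-phenylpentanoate
Conditions: (COCl)2 (1.2 equiv), N,N-dimethylformamide (cat.), CH2Cl2, 0 °C → rt; evaporate, use crude
Reagents that add atoms: oxalyl chloride O=C(Cl)C(=O)Cl
Why: Acid chloride formation with oxalyl chloride under Vilsmeier catalysis is cold and neutral enough to spare the methyl ester and to suppress acyl chloride/ester interchange, the only pathway that could erode the enantiomeric purity; the stereocentre is untouched and is called R only because COCl outranks CO2Me.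

Step 3
Reactants: 4 acetylene
Product: 7 (triisopropylsilyloxy)ethyne, via lithium acetylide 5 (not isolated), via lithium ethynolate 6 (not isolated)
Conditions: HC≡CH (excess), n-BuLi, THF, −78 °C; LiOOt-Bu (from t-BuOOH and LiN(SiMe3)2), −78 → −20 °C; i-Pr3SiOSO2CF3, −78 °C → rt; distil
Reagents that add atoms: tert-butyl hydroperoxide CC(C)(C)OO; triisopropylsilyl trifluoromethanesulfonate CC(C)[Si](C(C)C)(C(C)C)OS(=O)(=O)C(F)(F)F
Why: Julia-type oxidation of a lithium acetylide by lithium tert-butyl peroxide gives the ynolate, and the bulky silyl triflate traps it on oxygen as in the usual preparation of triisopropylsilyl ynol ethers from terminal alkynes, the large silyl group also slowing the oxygen-to-carbon silyl shift to a silylketene.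

Step 4
Reactants: 3 methyl (3R)-5-chloro-5-oxo-3-phenylpentanoate; 7 (triisopropylsilyloxy)ethyne
Product: 9 methyl (3R)-3-[2-oxo-4-(triisopropylsilyloxy)cyclobut-3-en-1-yl]-3-phenylpropanoate (epimeric at the ring carbon), via ketene 8 (not isolated)
Conditions: 7 (1.5 equiv), Et3N (1.2 equiv, added slowly), CH2Cl2, 0 °C → rt
Reagents that add atoms: none
Why: Dehydrochlorination gives the monosubstituted ketene 8, which the electron-rich ynol ether captures in a thermal [2+2] cycloaddition (its CH carbon to the ketene carbonyl carbon, its oxygen-bearing carbon to the ketene α-carbon), the known route from ketenes and alkoxy- or silyloxyalkynes to 3-oxy-substituted cyclobutenones; the new ring stereocentre is left uncontrolled because step 9 destroys it.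

Step 5
Reactants: 10 3-(4-methoxyphenyl)propanal; 11 ethynylmagnesium bromide
Product: 12 rac-5-(4-methoxyphenyl)pent-1-yn-3-ol
Conditions: HC≡CMgBr (0.5 M in THF, 1.3 equiv), THF, 0 °C → rt; then H2O
Reagents that add atoms: none
Why: Grignard 1,2-addition of the commercial ethynylmagnesium bromide solution to an aldehyde, the carbinol centre being formed as a racemate on purpose because step 6 removes it.

Step 6
Reactants: 12 rac-5-(4-methoxyphenyl)pent-1-yn-3-ol
Product: 13 5-(4-methoxyphenyl)pent-1-yn-3-one
Conditions: Dess–Martin periodinane (1.2 equiv), CH2Cl2, 0 °C → rt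
Reagents that add atoms: none
Why: Dess–Martin oxidation of a secondary propargylic alcohol under neutral, non-nucleophilic conditions that a terminal alkynyl ketone (a Michael acceptor) should tolerate.

Step 7
Reactants: 13 5-(4-methoxyphenyl)pent-1-yn-3-one
Product: 14 2-ethynyl-2-[2-(4-methoxyphenyl)ethyl]-1,3-dioxolane
Conditions: Me3SiOCH2CH2OSiMe3 (1.5 equiv), Me3SiOSO2CF3 (5 mol%), CH2Cl2, −78 → −20 °C; pyridine quench
Reagents that add atoms: 1,2-bis(trimethylsilyloxy)ethane C[Si](C)(C)OCCO[Si](C)(C)C
Why: Noyori ketalisation, an aprotic low-temperature acetal formation driven by loss of hexamethyldisiloxane, which avoids the conjugate addition of free diol to the ynone that protic ketalisation invites.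

Step 8
Reactants: 14 2-ethynyl-2-[2-(4-methoxyphenyl)ethyl]-1,3-dioxolane
Product: 17 2-[2-(4-methoxyphenyl)ethyl]-2-[(triisopropylsilyloxy)ethynyl]-1,3-dioxolane, via lithium acetylide 15 (not isolated), via lithium ynolate 16 (not isolated)
Conditions: n-BuLi, THF, −78 °C; LiOOt-Bu (from t-BuOOH and LiN(SiMe3)2), −78 → 0 °C; i-Pr3SiOSO2CF3, −78 °C → rt
Reagents that add atoms: tert-butyl hydroperoxide CC(C)(C)OO; triisopropylsilyl trifluoromethanesulfonate CC(C)[Si](C(C)C)(C(C)C)OS(=O)(=O)C(F)(F)F
Why: Julia-type oxidation of the lithium acetylide to the ynolate and O-silylation with the bulky silyl triflate, the standard access to triisopropylsilyl ynol ethers from terminal alkynes, with the ketal and the aryl ether inert to base and peroxide.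

Step 9
Reactants: 9 methyl (3R)-3-[2-oxo-4-(triisopropylsilyloxy)cyclobut-3-en-1-yl]-3-phenylpropanoate; 17 2-[2-(4-methoxyphenyl)ethyl]-2-[(triisopropylsilyloxy)ethynyl]-1,3-dioxolane
Product: 22 methyl (3S)-3-{2-hydroxy-3-{2-[2-(4-methoxyphenyl)ethyl]-1,3-dioxolan-2-yl}-4,6-bis(triisopropylsilyloxy)phenyl}-3-phenylpropanoate, via vinylketene 18 (not isolated), via vinylcyclobutenone 19 (not isolated), via dienylketene 20 (not isolated), via cyclohexadienone 21 (not isolated)
Conditions: 17 (1.3 equiv), toluene (0.5 M, degassed), 110 °C, sealed tube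
Reagents that add atoms: none
Why: Heating opens 9 by 4π-electrocyclic cleavage of its C(=O)–CH(alkyl) bond to the vinylketene 18, whose ketene C=C bond adds the ynol ether 17 in a [2+2] cycloaddition to give 19; this opens again to the dienylketene 20, which closes by 6π-electrocyclisation to 21 and tautomerises to the phenol 22. The closest known reaction type is the thermal benzannulation of cyclobutenones with alkoxy- or silyloxyalkynes (Danheiser benzannulation), extended here to a 3-silyloxycyclobutenone so that a phloroglucinol pattern results. Ring A is closed by the thermal disrotatory 6π-electrocyclisation that forms C4a–C8a, after the cycloaddition has made C8–C8a and C6–C7. No stereocentre is formed: the ring carbon of 9 becomes sp2 (C4a), and the existing C4 stereocentre, adjacent to but not part of the reacting π-system, is carried through (called S in 22 only because the new aryl group outranks phenyl). The one selectivity needed is the orientation of the ketene–alkyne cycloaddition, secured by the polarisation of the ynol ether, whose nucleophilic ketal-bearing carbon attacks the ketene carbonyl carbon while the oxygen-bearing carbon joins the ketene α-carbon; this leaves the former ketene oxygen as the only free hydroxyl, on C8a. Outward rotation of the C4 side chain in the first ring opening keeps its C–H away from the ketene and so avoids a 1,5-hydrogen shift.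

Step 10
Reactants: 22 methyl (3S)-3-{2-hydroxy-3-{2-[2-(4-methoxyphenyl)ethyl]-1,3-dioxolan-2-yl}-4,6-bis(triisopropylsilyloxy)phenyl}-3-phenylpropanoate
Product: 24 (4S)-8-[3-(4-methoxyphenyl)propanoyl]-4-phenyl-5,7-bis(triisopropylsilyloxy)-3,4-dihydro-2H-chromen-2-one, via keto phenol ester 23 (not isolated)
Conditions: 1 M aq. HCl, THF, rt; then 4-MeC6H4SO3H·H2O (10 mol%), toluene, 80 °C
Reagents that add atoms: water O
Why: Acid hydrolysis of the dioxolane (whose ionisation leads productively to the C8 ketone) followed by acid-catalysed lactonisation of the only free phenol, on C8a, with the methyl ester closes the six-membered lactone, while both aryl silyl ethers should withstand the conditions so that O5 cannot compete and the non-enolisable C4 centre is untouched.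

Step 11
Reactants: 24 (4S)-8-[3-(4-methoxyphenyl)propanoyl]-4-phenyl-5,7-bis(triisopropylsilyloxy)-3,4-dihydro-2H-chromen-2-one
Product: 25 (4S)-5,7-dihydroxy-8-[3-(4-methoxyphenyl)propanoyl]-4-phenyl-3,4-dihydro-2H-chromen-2-one (CNP0240692.1)
Conditions: HF·pyridine, pyridine, THF, 0 °C → rt
Reagents that add atoms: none
Why: Fluoride-mediated cleavage of both aryl silyl ethers under buffered, weakly acidic, anhydrous conditions, which should spare the lactone and generate no phenoxide that could open it and move the acyl group to O5.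

Compound list
1 | 3-phenylglutaric anhydride (4-phenyloxane-2,6-dione) | O=C1CC(c2ccccc2)CC(=O)O1 | starting material
2 | (3S)-5-methoxy-5-oxo-3-phenylpentanoic acid | COC(=O)C[C@@H](c1ccccc1)CC(=O)O | intermediate
3 | methyl (3R)-5-chloro-5-oxo-3-phenylpentanoate | COC(=O)C[C@@H](c1ccccc1)CC(=O)Cl | intermediate
4 | acetylene | C#C | starting material
5 | lithium acetylide | [Li]C#C | intermediate
6 | lithium ethynolate | [Li]OC#C | intermediate
7 | (triisopropylsilyloxy)ethyne | C#CO[Si](C(C)C)(C(C)C)C(C)C | intermediate
8 | methyl (3R)-5-oxo-3-phenylpent-4-enoate (ketene) | COC(=O)C[C@@H](c1ccccc1)C=C=O | intermediate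
9 | methyl (3R)-3-[2-oxo-4-(triisopropylsilyloxy)cyclobut-3-en-1-yl]-3-phenylpropanoate, ring carbon unassigned | COC(=O)C[C@@H](c1ccccc1)C1C(=O)C=C1O[Si](C(C)C)(C(C)C)C(C)C | intermediate
10 | 3-(4-methoxyphenyl)propanal | COc1ccc(CCC=O)cc1 | starting material
11 | ethynylmagnesium bromide | C#C[Mg]Br | starting material
12 | rac-5-(4-methoxyphenyl)pent-1-yn-3-ol | COc1ccc(CCC(O)C#C)cc1 | intermediate
13 | 5-(4-methoxyphenyl)pent-1-yn-3-one | COc1ccc(CCC(=O)C#C)cc1 | intermediate
14 | 2-ethynyl-2-[2-(4-methoxyphenyl)ethyl]-1,3-dioxolane | COc1ccc(CCC2(C#C)OCCO2)cc1 | intermediate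
15 | lithium {2-[2-(4-methoxyphenyl)ethyl]-1,3-dioxolan-2-yl}acetylide | COc1ccc(CCC2(C#C[Li])OCCO2)cc1 | intermediate
16 | lithium 2-{2-[2-(4-methoxyphenyl)ethyl]-1,3-dioxolan-2-yl}ethynolate | COc1ccc(CCC2(C#CO[Li])OCCO2)cc1 | intermediate
17 | 2-[2-(4-methoxyphenyl)ethyl]-2-[(triisopropylsilyloxy)ethynyl]-1,3-dioxolane | COc1ccc(CCC2(C#CO[Si](C(C)C)(C(C)C)C(C)C)OCCO2)cc1 | intermediate
18 | methyl (3R,4Z)-7-oxo-3-phenyl-5-(triisopropylsilyloxy)hepta-4,6-dienoate (vinylketene) | COC(=O)C[C@@H](c1ccccc1)/C=C(\O[Si](C(C)C)(C(C)C)C(C)C)C=C=O | intermediate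
19 | methyl (3R,4Z)-5-{3-{2-[2-(4-methoxyphenyl)ethyl]-1,3-dioxolan-2-yl}-4-oxo-2-(triisopropylsilyloxy)cyclobut-2-en-1-yl}-3-phenyl-5-(triisopropylsilyloxy)pent-4-enoate, ring carbon unassigned | COC(=O)C[C@@H](c1ccccc1)/C=C(\O[Si](C(C)C)(C(C)C)C(C)C)C1C(=O)C(C2(CCc3ccc(OC)cc3)OCCO2)=C1O[Si](C(C)C)(C(C)C)C(C)C | intermediate
20 | methyl (3R,4Z,6E)-8-{2-[2-(4-methoxyphenyl)ethyl]-1,3-dioxolan-2-yl}-9-oxo-3-phenyl-5,7-bis(triisopropylsilyloxy)nona-4,6,8-trienoate (dienylketene) | COC(=O)C[C@@H](c1ccccc1)/C=C(\O[Si](C(C)C)(C(C)C)C(C)C)/C=C(/O[Si](C(C)C)(C(C)C)C(C)C)\C(=C=O)C1(CCc2ccc(OC)cc2)OCCO1 | intermediate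
21 | methyl (3R)-3-{3-{2-[2-(4-methoxyphenyl)ethyl]-1,3-dioxolan-2-yl}-2-oxo-4,6-bis(triisopropylsilyloxy)cyclohexa-3,5-dien-1-yl}-3-phenylpropanoate, ring carbon unassigned | COC(=O)C[C@@H](c1ccccc1)C1C(=O)C(C2(CCc3ccc(OC)cc3)OCCO2)=C(O[Si](C(C)C)(C(C)C)C(C)C)C=C1O[Si](C(C)C)(C(C)C)C(C)C | intermediate
22 | methyl (3S)-3-{2-hydroxy-3-{2-[2-(4-methoxyphenyl)ethyl]-1,3-dioxolan-2-yl}-4,6-bis(triisopropylsilyloxy)phenyl}-3-phenylpropanoate | COC(=O)C[C@@H](c1ccccc1)c1c(O)c(C2(CCc3ccc(OC)cc3)OCCO2)c(O[Si](C(C)C)(C(C)C)C(C)C)cc1O[Si](C(C)C)(C(C)C)C(C)C | intermediate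
23 | methyl (3S)-3-{2-hydroxy-3-[3-(4-methoxyphenyl)propanoyl]-4,6-bis(triisopropylsilyloxy)phenyl}-3-phenylpropanoate | COC(=O)C[C@@H](c1ccccc1)c1c(O)c(C(=O)CCc2ccc(OC)cc2)c(O[Si](C(C)C)(C(C)C)C(C)C)cc1O[Si](C(C)C)(C(C)C)C(C)C | intermediate
24 | (4S)-8-[3-(4-methoxyphenyl)propanoyl]-4-phenyl-5,7-bis(triisopropylsilyloxy)-3,4-dihydro-2H-chromen-2-one | COc1ccc(CCC(=O)c2c(O[Si](C(C)C)(C(C)C)C(C)C)cc(O[Si](C(C)C)(C(C)C)C(C)C)c3c2OC(=O)C[C@H]3c2ccccc2)cc1 | intermediate
25 | (4S)-5,7-dihydroxy-8-[3-(4-methoxyphenyl)propanoyl]-4-phenyl-3,4-dihydro-2H-chromen-2-one | COc1ccc(CCC(=O)c2c(O)cc(O)c3c2OC(=O)C[C@H]3c2ccccc2)cc1 | target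

Total step count: 11.
Longest linear sequence: 7 steps (steps 5, 6, 7, 8, 9, 10 and 11, from 3-(4-methoxyphenyl)propanal).

Steps most likely to fail

Step 9. Ring opening of the push–pull 3-silyloxycyclobutenone may be slow. Capture of the electron-rich vinylketene by the hindered, quaternary-substituted ynol ether may then lose out to ketene dimerisation or to thermal silyl migration in the ynol ether. The fallback sets out from 9 and 7 and comes back at 23: ring A is built with the unhindered parent ynol ether and the acyl chain is attached afterwards. Heating 9 with 7 (toluene, 110 °C) should give methyl (3S)-3-[2-hydroxy-4,6-bis(triisopropylsilyloxy)phenyl]-3-phenylpropanoate F1 by the same pericyclic sequence with far less steric demand. Its bromomagnesium phenoxide (EtMgBr, toluene) is then C-acylated with 3-(4-methoxyphenyl)propanoyl chloride at the position ortho to the phenoxide oxygen by metal-templated ortho-acylation. C8 is the only free ortho position and C6 is shielded by two silyloxy groups, so this gives 23, and the lactonisation stage of step 10 leads on to 24.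

Step 3. The parent ynolate may be silylated on carbon, the terminal silyl ynol ether may isomerise to the silylketene, and monolithium acetylide may disproportionate on warming before it is oxidised. Step 4 consumes 7 and fails with it. The fallback sets out from 3 and comes back at 9, bypassing steps 3 and 4. Tert-butoxyethyne F3, an established and more nucleophilic ketene trap, is made from KOt-Bu and trichloroethylene via (E)-1,2-dichloro-1-(tert-butoxy)ethene F2, followed by n-BuLi and protonation. Its [2+2] cycloaddition with ketene 8 (from 3 and Et3N) should give methyl (3R)-3-(2-tert-butoxy-4-oxocyclobut-2-en-1-yl)-3-phenylpropanoate F4. Treatment with i-Pr3SiOSO2CF3 and 2,6-lutidine then silylates the carbonyl oxygen of this vinylogous tert-butyl ester and expels isobutene, by analogy with the silyl triflate cleavage of tert-butyl esters. This gives 9 without passing through the free 1,3-dione, so the position of the ring substituent is kept.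

Step 7. Conjugate addition to the terminal ynone, or its oligomerisation, may compete with a sluggish ketalisation of the deactivated carbonyl group. The fallback sets out from 10 and comes back at 14, replacing steps 5 to 7: the alkyne terminus is capped before the ketone is made. Lithium (trimethylsilyl)acetylide adds to 10 to give rac-5-(4-methoxyphenyl)-1-(trimethylsilyl)pent-1-yn-3-ol F5. Dess–Martin oxidation gives 5-(4-methoxyphenyl)-1-(trimethylsilyl)pent-1-yn-3-one F6, a silyl-capped ynone that is a poor Michael acceptor. Ethylene glycol with 4-MeC6H4SO3H·H2O (benzene, Dean–Stark) converts it into 2-[2-(4-methoxyphenyl)ethyl]-2-[(trimethylsilyl)ethynyl]-1,3-dioxolane F7, and K2CO3 in MeOH removes the silyl group to give 14.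

Further compounds
F1 | step 9 | methyl (3S)-3-[2-hydroxy-4,6-bis(triisopropylsilyloxy)phenyl]-3-phenylpropanoate | COC(=O)C[C@@H](c1ccccc1)c1c(O)cc(O[Si](C(C)C)(C(C)C)C(C)C)cc1O[Si](C(C)C)(C(C)C)C(C)C
F2 | step 3 | (E)-1,2-dichloro-1-(tert-butoxy)ethene | CC(C)(C)O/C(Cl)=C\Cl
F3 | step 3 | tert-butoxyethyne | C#COC(C)(C)C
F4 | step 3 | methyl (3R)-3-(2-tert-butoxy-4-oxocyclobut-2-en-1-yl)-3-phenylpropanoate, ring carbon unassigned | COC(=O)C[C@@H](c1ccccc1)C1C(=O)C=C1OC(C)(C)C
F5 | step 7 | rac-5-(4-methoxyphenyl)-1-(trimethylsilyl)pent-1-yn-3-ol | COc1ccc(CCC(O)C#C[Si](C)(C)C)cc1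
F6 | step 7 | 5-(4-methoxyphenyl)-1-(trimethylsilyl)pent-1-yn-3-one | COc1ccc(CCC(=O)C#C[Si](C)(C)C)cc1
F7 | step 7 | 2-[2-(4-methoxyphenyl)ethyl]-2-[(trimethylsilyl)ethynyl]-1,3-dioxolane | COc1ccc(CCC2(C#C[Si](C)(C)C)OCCO2)cc1
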